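In percent of the acidic substrate charged, the earlier plateaus read about 81 % in the violet run and 47 % in the ochre run, and the hunch that Tuesday's, at 120 °C against Monday's 100 °C, finishes higher has to answer to those readings first.

| flask | acidic substrate | free base | electrophile | temperature | remark | time |
|---|---|---|---|---|---|---|
| violet | 0.32 M | 0.26 M | 0.52 M | 105 °C | run made earlier |  |
| ochre | 0.55 M | 0.26 M | 0.52 M | 116 °C | run made earlier |  |
| Monday's | 0.26 M | 0.260 M | 0.520 M | 100 °C |  | 8.0 h |
| Tuesday's | 0.40 M | 0.260 M | 0.520 M | 120 °C |  | 8.0 h |

- violet (time / h: target / %, acidic substrate / %): 1.00: 79, 18; 2.50: 82, 18; 3.00: 81, 18; 5.00: 82, 18; 6.00: 80, 18; 8.00: 80, 19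
- ochre (time / h: target / %, acidic substrate / %): 0.200: 46, 51; 0.667: 48, 55; 1.00: 46, 55; 1.33: 46, 53; 2.50: 47, 53; 4.00: 48, 51

(standard deviation of a reading: 1.5 percentage points)

- percent here means acidic substrate units held: one side product counts as two
- what is said of target includes crystals
- crystals is a solid; its amount is given per volume of the solution
- on the list of suspects stand: acidic substrate + free base <-> protonated base + anion; acidic substrate + anion -> side product; crystals <-> target; electrophile + anion -> target

- which one finishes higher in amount of target, in percent of the acidic substrate charged ("neither" within 2 percentage points) (Monday's / Tuesday's / neither)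
- amount of target at the end, in percent of the acidic substrate charged, Monday's
- amount of target at the end, in percent of the acidic substrate charged, Tuesday's

Free base charged, as a fraction of acidic substrate charged, is 81.2 % in the violet run and 47.3 % in the ochre run, and the plateaus sit on these fractions within the scatter, at 105 °C and 116 °C alike. That reads as free base being the limiting reagent. For Tuesday's the fraction is 65.0 %, and this quantity, free base charged over acidic substrate charged, capped at the whole charge, is the base ceiling. Monday's stands at the crossing where the fraction reaches the whole charge, with a ceiling of 100 %, higher than Tuesday's by 35 percentage points. The ochre run already stood on its plateau at 0.200 h, far short of 8.0 h, though Monday's is cooler than both runs.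

The forecast names Monday's, with 97 % for Monday's and 65 % for Tuesday's. Its Tuesday figure is the ceiling; its Monday figure stands below the ceiling reckoned here, on the grounds of “second-order decay as protonated base builds up”.

Monday's ends at 99.7 % against a ceiling of 100 %, and Tuesday's at 64.9 % against a ceiling of 65.0 %, so Monday's finishes higher. Monday's answer has moved by 5 points at 0.274 M of acidic substrate, against 0.26 M charged. The neighbour, Monday's recipe with 0.44 M of acidic substrate, has a base ceiling of 59.1 %; it gives 59.0 %, with unbound free base at 0 % of its charge and unbound acidic substrate at 41 % of its charge.

    acidic substrate + free base ⇌ protonated base + anion, settled at all times (K = 2.20, ΔH = 26.0 kJ/mol)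
    acidic substrate + anion → side product (k = 0.00559 /M/min, Ea = 99.0 kJ/mol)
    crystals ⇌ target, rate k3*(cs3 - [target]) while solid is left; crystals form when [target] > cs3 (solubility = 0.130 M, k = 0.428 /min)
    electrophile + anion → target (k = 1.60 /M/min, Ea = 82.0 kJ/mol)
    (constants at 100 °C)

(The earlier runs and the new flask are simulated with constants of no real substance, and the scatter is random.)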